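The data were generated by integration from invented constants; the scatter is artificial.

- A leftover opens the dawn flask, the flask asked about: taken one to one, its charge leaves 0.570 M of reagent over, with starting material as the limiting reagent, yet its target bends over and reads 33.2% at 50.0 h.

all flasks: starting material 0.71 M; reagent 1.28 M
- dawn: protic impurity 0.071 M; temperature 25 °C; the very flask that is asked about, followed so far
- noon: protic impurity 0.048 M; temperature 20 °C; run made earlier
- flask: protic impurity 0.0710 M; temperature 25 °C; time 2.5 d

| dawn: time / h | dawn: target / % | noon: time / h | noon: target / % |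
|---|---|---|---|
| 6.00 | 8.8 | 3.00 | 0.8 |
| 15.0 | 21.0 | 6.00 | 3.7 |
| 20.0 | 25.4 | 10.0 | 7.6 |
| 30.0 | 30.0 | 12.0 | 8.9 |
| 40.0 | 32.5 | 15.0 | 11.8 |
| 50.0 | 33.2 | 20.0 | 15.5 |

(readings scatter by 0.5 percentage points)

- west: at 2.5 d take out 90% of the target then present, then wait 30 h
- north: at 2.5 d raise the temperature by 25 K, then wait 30 h
- south: change nothing and wait 30 h more

- what is taken out of target is counted as made

- target, in percent of the starting material first charged, at 2.5 d
- which option adds most target ("none" when 2 percentage points or less is all one gets) (west / north / south / none)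
- target present, with what was taken out counted in, in percent of the starting material first charged, after west
- target present, with what was taken out counted in, in percent of the starting material first charged, after south

- The noon run changes impurity and temperature together, so this reckoning, my own, reads the curve of the dawn flask alone.
- The dawn target climbs from 6.00 h to 15.0 h at 0.0136 h⁻¹ as a fraction of the charge.
- Past the knee, the slope is 0.00460 h⁻¹ from 20.0 h to 30.0 h, around a mean target of 27.7%; this is less than the opening slope.
- From 40.0 h to 50.0 h, the slope is 7.00 × 10⁻⁴ h⁻¹, around 32.9%.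
- Taking the late slope as proportional to the gap, dY/dt = k(P − Y), with Y the target and P its level, these two pairs read k = 0.0757 h⁻¹ and P = 33.8%.
- Integrated, the gap P − Y decays as exp(−kt), so τ = ln(2)/k, the closing half-life, the time in which that gap halves, reads 9.15 h.
- From the last reading, the gap at 2.5 d is 0.27 percentage points, so the target reads 33.5%, and south adds 0.24 points, less than the margin. This curve does not show what the level is made of, so it gives no number for west or north.
- The forecast stands a little higher: 33.8% (32.8% to 34.8%), 34.2% after south, 34.4% after west with a range up to 45%, and best none, reading that “the impurity kills the active species and the plateau is not an equilibrium”.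
- The flask gives 33.8%, 34.2% after south and 42.9% after west; north adds 12 points, more than west's 9 points, so the best option is north.

    target ⇌ isomer of the product (K = 0.400, k = 8.03 × 10⁻⁴ min⁻¹, Ea = 105 kJ mol⁻¹, ΔH = −67.0 kJ mol⁻¹)
    reagent + intermediate D → side product (k = 0.00535 L mol⁻¹ min⁻¹, Ea = 82.0 kJ mol⁻¹)
    reagent + intermediate B → intermediate D (k = 0.00360 L mol⁻¹ min⁻¹, Ea = 60.0 kJ mol⁻¹)
    starting material ⇌ intermediate B (K = 2.80, k = 0.00537 min⁻¹, Ea = 94.0 kJ mol⁻¹, ΔH = −39.0 kJ mol⁻¹)
    starting material → intermediate C (k = 0.00397 min⁻¹, Ea = 101 kJ mol⁻¹)
    intermediate C → target (k = 0.00124 min⁻¹, Ea = 93.0 kJ mol⁻¹)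
    starting material + protic impurity → quenched substrate (k = 0.0418 L mol⁻¹ min⁻¹, Ea = 65.0 kJ mol⁻¹)
    starting material ⇌ intermediate A (K = 0.462, k = 0.00292 min⁻¹, Ea = 90.0 kJ mol⁻¹, ΔH = −21.0 kJ mol⁻¹)
    (constants at 25 °C)

- In the flask, intermediate C becomes target with a half-life of 9.32 h, while target and isomer of the product relax with 4.11 h, which is faster. At 60.0 h the flask holds isomer to target at 0.392, beside K1 = 0.40. τ was read off the gap of the dawn target, not off intermediate C, and it lies close to that half-life of intermediate C. Borrowed as a stand-in over 30 h, τ takes the flask's intermediate C from 7.47% to a reckoned 0.770%, the half-life of the step itself gives 0.802%, and 0.854% stands there.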